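**Plan**

1. Retrosynthesis: cut C3–C1' (Suzuki–Miyaura), then the C6–CH2 bond of the side chain (B-alkyl Suzuki–Miyaura), then in ring B the C4'–O bond of the dimethylpyran together with its C3–C4 bond (aldol/SNAr annulation with acetone) and the C2'–O bond (second SNAr).
2. Enabling feature: in ring B, C5' carries pyran C4, the pyran oxygen sits on C4' (ortho to C5') and the hydroxyl on C2' (para to C5'). With pyran C4 held as a ketone, the fluorides at C4' and C2' of a 2,4-difluoroaryl methyl ketone are both activated, and the linear ring fusion is fixed by the position of the acetyl group.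
3. Forward, branch 1: pyranone ring (key step, aryl C–O bond), then the C2' oxygen, then removal of the ketone helper by reduction/dehydration to the chromene, then the boronate.
4. Forward, branch 2: ring C by enaminone/iodine cyclisation of a symmetric 2,6-dihydroxyacetophenone (O1 fixed by symmetry), then iodination at C6 next to the chelated 5-OH.
5. Union at C3, alkyl chain at C6 from 2-methylbut-3-en-2-ol without any hydrogenation, then removal of the two MOM groups.
6. Stereochemistry: the target is achiral; its only stereo element, the cis C3=C4 bond of the chromene, is fixed by the six-membered ring when the chromanol is dehydrated.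

Key step: step 1

Assumption: iodination of 14 is taken to occur at C6, ortho to the chelated 5-hydroxyl, by analogy with 5-hydroxy-7-alkoxyflavones; ketone 1 is taken as a catalogue compound.

Step 1
Reactants: 1 1-(5-bromo-2,4-difluorophenyl)ethan-1-one
Product: 4 6-bromo-7-fluoro-2,2-dimethyl-2,3-dihydro-4H-chromen-4-one, via lithium enolate 2 (not isolated), via lithium aldolate 3 (not isolated)
Conditions: LiN(SiMe3)2, THF, −78 °C; acetone, −78 °C; then DMPU, −78 to 40 °C
Reagents that add atoms: acetone, CC(C)=O
Why: The lithium enolate 2 adds to acetone (aldol addition) and the tertiary lithium alkoxide 3 attacks the fluorine-bearing carbon ortho to the ketone, giving a Meisenheimer complex that is stabilised as the ketone enolate and by the meta fluorine and para bromine before LiF is lost (intramolecular SNAr, addition–elimination). The closest known reaction type is the base-mediated cyclisation of 1-(2-fluoroaryl)-3-hydroxyalkan-1-ones to chroman-4-ones, here run in tandem with the aldol addition that makes the hydroxy ketone. The six-membered ring closes by ortho-fused SNAr, formally a 6-exo-trig addition at the C–F carbon followed by loss of fluoride, and no stereocentre is formed because C2 carries two methyl groups. The step needs site selectivity between the two C–F bonds and chemoselectivity against retro-aldol: only the ortho fluoride can be reached by the tethered alkoxide through a six-membered transition state, the para fluoride would require an intermolecular attack, and retro-aldol is reversible whereas loss of LiF is not. The silylamide base should deprotonate the methyl ketone and not the ring C–H between the two fluorines, and the C–Br bond, meta to the carbonyl, is not activated.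

Step 2
Reactants: 4 6-bromo-7-fluoro-2,2-dimethyl-2,3-dihydro-4H-chromen-4-one
Product: 7 6-bromo-7-(methoxymethoxy)-2,2-dimethyl-2,3-dihydro-4H-chromen-4-one, via aryl trimethylsilyl ether 5 (not isolated), via potassium phenolate 6 (not isolated)
Conditions: KOSiMe3, DMF, 70 °C; then MOMCl, 0 °C to rt
Reagents that add atoms: potassium trimethylsilanolate, C[Si](C)(C)[O-].[K+]; chloromethyl methyl ether (MOMCl), COCCl
Why: Trimethylsilanolate acts as a hydroxide surrogate in an SNAr at C7, which is para to the ketone and ortho to bromine, a second silanolate removes the silyl group from 5, and the phenolate 6 is O-alkylated by MOMCl (Williamson ether synthesis); the weakly basic silanolate should neither enolise nor open the chromanone.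

Step 3
Reactants: 7 6-bromo-7-(methoxymethoxy)-2,2-dimethyl-2,3-dihydro-4H-chromen-4-one
Product: 9 6-bromo-7-(methoxymethoxy)-2,2-dimethyl-2H-chromene, via racemic chroman-4-ol 8 (not isolated)
Conditions: NaBH4, MeOH/THF, 0 °C to rt; work-up; then PPTS (cat.), toluene, 80 °C
Reagents that add atoms: none
Why: NaBH4 reduces the aryl ketone to the racemic chromanol 8 (1,2-hydride reduction), and mild acid then ionises the benzylic alcohol, whose cation is stabilised by the ortho ring oxygen and the para OMOM group, to give the alkene by E1 dehydration; the stereocentre of 8 is lost and the double bond is cis because it lies in the six-membered ring.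

Step 4
Reactants: 9 6-bromo-7-(methoxymethoxy)-2,2-dimethyl-2H-chromene
Product: 10 2-[7-(methoxymethoxy)-2,2-dimethyl-2H-chromen-6-yl]-4,4,5,5-tetramethyl-1,3,2-dioxaborolane
Conditions: B2pin2, PdCl2(dppf) (cat.), KOAc, 1,4-dioxane, 90 °C
Reagents that add atoms: bis(pinacolato)diboron (B2pin2), CC1(C)OB(OC1(C)C)B1OC(C)(C)C(C)(C)O1
Why: Miyaura borylation (oxidative addition of the aryl bromide to zerovalent palladium, acetate-assisted transmetalation with B2pin2, reductive elimination) should convert the bromide to the pinacol boronate while the chromene alkene and the MOM ether stay untouched.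

Step 5
Reactants: 11 1-(2,4,6-trihydroxyphenyl)ethan-1-one
Product: 12 1-[2,6-dihydroxy-4-(methoxymethoxy)phenyl]ethan-1-one
Conditions: MOMCl (1.05 equiv), i-Pr2NEt, THF, 0 °C
Reagents that add atoms: chloromethyl methyl ether (MOMCl), COCCl
Why: The 4-hydroxyl is the most acidic and the only one not hydrogen-bonded to the ketone, so one equivalent of MOMCl with a hindered amine should alkylate it selectively (Williamson-type O-alkylation) and leave a symmetric 2,6-diol.

Step 6
Reactants: 12 1-[2,6-dihydroxy-4-(methoxymethoxy)phenyl]ethan-1-one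
Product: 14 5-hydroxy-3-iodo-7-(methoxymethoxy)-4H-chromen-4-one, via enaminone 13 (not isolated)
Conditions: Me2NCH(OMe)2, toluene, 90 °C; evaporate; then I2, CHCl3, rt
Reagents that add atoms: N,N-dimethylformamide dimethyl acetal, COC(OC)N(C)C; iodine, II
Why: Condensation of the methyl ketone with the amide acetal gives enaminone 13, and iodine then iodinates its α-carbon while one of the two equivalent ortho hydroxyls adds to the iminium carbon and dimethylamine is expelled (iodine-mediated enaminone cyclisation to a 3-iodochromone); because the 2,6-diol is symmetric only one chromone can form, and the other hydroxyl becomes the chelated 5-OH.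

Step 7
Reactants: 14 5-hydroxy-3-iodo-7-(methoxymethoxy)-4H-chromen-4-one
Product: 15 5-hydroxy-3,6-diiodo-7-(methoxymethoxy)-4H-chromen-4-one
Conditions: BnMe3N+ ICl2−, CaCO3, CH2Cl2/MeOH, rt
Reagents that add atoms: benzyltrimethylammonium dichloroiodate, C[N+](C)(C)Cc1ccccc1.Cl[I-]Cl
Why: Electrophilic aromatic iodination: the free, chelated 5-hydroxyl should direct the reagent to its only ortho position, C6, as is known for 5-hydroxy-7-alkoxyflavones with this reagent, while CaCO3 takes up HCl so that the MOM ether survives.

Step 8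
Reactants: 15 5-hydroxy-3,6-diiodo-7-(methoxymethoxy)-4H-chromen-4-one; 10 2-[7-(methoxymethoxy)-2,2-dimethyl-2H-chromen-6-yl]-4,4,5,5-tetramethyl-1,3,2-dioxaborolane
Product: 16 5-hydroxy-6-iodo-7-(methoxymethoxy)-3-[7-(methoxymethoxy)-2,2-dimethyl-2H-chromen-6-yl]-4H-chromen-4-one
Conditions: PdCl2(dppf) (cat.), K2CO3, 1,4-dioxane/H2O, 60 °C; 10 (1.05 equiv)
Reagents that add atoms: none
Why: Suzuki–Miyaura coupling: oxidative addition should take place at the C3–I bond of the electron-poor iodoenone much faster than at the C6–I bond, which is flanked by the phenolate and the OMOM group, so one equivalent of boronate 10 should give the isoflavone with the C6 iodide intact.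

Step 9
Reactants: 16 5-hydroxy-6-iodo-7-(methoxymethoxy)-3-[7-(methoxymethoxy)-2,2-dimethyl-2H-chromen-6-yl]-4H-chromen-4-one
Product: 17 5-hydroxy-6-(3-hydroxy-3-methylbutyl)-7-(methoxymethoxy)-3-[7-(methoxymethoxy)-2,2-dimethyl-2H-chromen-6-yl]-4H-chromen-4-one
Conditions: 2-methylbut-3-en-2-ol, 9-BBN-H (excess), THF, rt (separate flask); then 16, PdCl2(dppf) (cat.), K3PO4, DMF/H2O, 60 °C
Reagents that add atoms: 2-methylbut-3-en-2-ol, CC(C)(O)C=C
Why: 9-BBN-H adds to the terminal alkene with anti-Markovnikov selectivity, and the primary alkylborane transfers its alkyl group to the arylpalladium iodide after activation by aqueous phosphate (B-alkyl Suzuki–Miyaura coupling), which installs the saturated hydroxylated chain without a hydrogenation that would also reduce the chromene double bond.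

Step 10
Reactants: 17 5-hydroxy-6-(3-hydroxy-3-methylbutyl)-7-(methoxymethoxy)-3-[7-(methoxymethoxy)-2,2-dimethyl-2H-chromen-6-yl]-4H-chromen-4-one
Product: 18 5,7-dihydroxy-6-(3-hydroxy-3-methylbutyl)-3-(7-hydroxy-2,2-dimethyl-2H-chromen-6-yl)-4H-chromen-4-one
Conditions: ZnBr2, n-PrSH, CH2Cl2, 0 °C
Reagents that add atoms: none
Why: ZnBr2 activates the acetal oxygens and the thiol captures the methoxymethyl cation (Lewis acid-mediated acetal cleavage), so both aryl MOM ethers should be removed within minutes at 0 °C without a protic acid that could ionise the tertiary alcohol beside the 5- and 7-hydroxyls or open the chromene.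

**Compound list**

1 | 1-(5-bromo-2,4-difluorophenyl)ethan-1-one | CC(=O)c1cc(Br)c(F)cc1F | starting material
2 | lithium 1-(5-bromo-2,4-difluorophenyl)ethen-1-olate (lithium enolate) | [Li+].[O-]C(=C)c1cc(Br)c(F)cc1F | intermediate
3 | lithium 4-(5-bromo-2,4-difluorophenyl)-2-methyl-4-oxobutan-2-olate (lithium aldolate) | [Li+].CC(C)([O-])CC(=O)c1cc(Br)c(F)cc1F | intermediate
4 | 6-bromo-7-fluoro-2,2-dimethyl-2,3-dihydro-4H-chromen-4-one | CC1(C)CC(=O)c2cc(Br)c(F)cc2O1 | intermediate
5 | 6-bromo-2,2-dimethyl-7-[(trimethylsilyl)oxy]-2,3-dihydro-4H-chromen-4-one | CC1(C)CC(=O)c2cc(Br)c(O[Si](C)(C)C)cc2O1 | intermediate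
6 | potassium 6-bromo-2,2-dimethyl-4-oxo-3,4-dihydro-2H-chromen-7-olate | [K+].CC1(C)CC(=O)c2cc(Br)c([O-])cc2O1 | intermediate
7 | 6-bromo-7-(methoxymethoxy)-2,2-dimethyl-2,3-dihydro-4H-chromen-4-one | COCOc1cc2OC(C)(C)CC(=O)c2cc1Br | intermediate
8 | 6-bromo-7-(methoxymethoxy)-2,2-dimethyl-3,4-dihydro-2H-chromen-4-ol (racemic) | COCOc1cc2OC(C)(C)CC(O)c2cc1Br | intermediate
9 | 6-bromo-7-(methoxymethoxy)-2,2-dimethyl-2H-chromene | COCOc1cc2OC(C)(C)C=Cc2cc1Br | intermediate
10 | 2-[7-(methoxymethoxy)-2,2-dimethyl-2H-chromen-6-yl]-4,4,5,5-tetramethyl-1,3,2-dioxaborolane | COCOc1cc2OC(C)(C)C=Cc2cc1B1OC(C)(C)C(C)(C)O1 | intermediate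
11 | 1-(2,4,6-trihydroxyphenyl)ethan-1-one | CC(=O)c1c(O)cc(O)cc1O | starting material
12 | 1-[2,6-dihydroxy-4-(methoxymethoxy)phenyl]ethan-1-one | COCOc1cc(O)c(C(C)=O)c(O)c1 | intermediate
13 | (E)-1-[2,6-dihydroxy-4-(methoxymethoxy)phenyl]-3-(dimethylamino)prop-2-en-1-one | COCOc1cc(O)c(C(=O)/C=C/N(C)C)c(O)c1 | intermediate
14 | 5-hydroxy-3-iodo-7-(methoxymethoxy)-4H-chromen-4-one | COCOc1cc(O)c2c(c1)occ(I)c2=O | intermediate
15 | 5-hydroxy-3,6-diiodo-7-(methoxymethoxy)-4H-chromen-4-one | COCOc1cc2occ(I)c(=O)c2c(O)c1I | intermediate
16 | 5-hydroxy-6-iodo-7-(methoxymethoxy)-3-[7-(methoxymethoxy)-2,2-dimethyl-2H-chromen-6-yl]-4H-chromen-4-one | COCOc1cc2occ(-c3cc4C=CC(C)(C)Oc4cc3OCOC)c(=O)c2c(O)c1I | intermediate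
17 | 5-hydroxy-6-(3-hydroxy-3-methylbutyl)-7-(methoxymethoxy)-3-[7-(methoxymethoxy)-2,2-dimethyl-2H-chromen-6-yl]-4H-chromen-4-one | COCOc1cc2occ(-c3cc4C=CC(C)(C)Oc4cc3OCOC)c(=O)c2c(O)c1CCC(C)(C)O | intermediate
18 | 5,7-dihydroxy-6-(3-hydroxy-3-methylbutyl)-3-(7-hydroxy-2,2-dimethyl-2H-chromen-6-yl)-4H-chromen-4-one | CC(C)(O)CCc1c(O)cc2occ(-c3cc4c(cc3O)OC(C)(C)C=C4)c(=O)c2c1O | target

**Step count and risks**

Total steps: 10. Longest linear sequence: 7 (steps 1–4, then 8–10); the second branch is steps 5–7.

Most likely to fail, in this order: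

Step 9. Oxidative addition at the doubly ortho-substituted iodophenolate may be slow, and β-hydride elimination of the alkylpalladium intermediate may then lead to protodeiodination instead of coupling. The fallback sets out from 16 and replaces the organoborane by an organozinc under base-free conditions. Negishi coupling of 16 with [3-methyl-3-(trimethylsilyloxy)butyl]zinc bromide (from the silylated 4-bromo-2-methylbutan-2-ol and zinc dust with LiCl) under Pd(OAc)2/CPhos in THF/NMP at rt to 40 °C should give the silyl ether 5-hydroxy-7-(methoxymethoxy)-3-[7-(methoxymethoxy)-2,2-dimethyl-2H-chromen-6-yl]-6-{3-methyl-3-[(trimethylsilyl)oxy]butyl}-4H-chromen-4-one F1. Methanolysis with K2CO3 in MeOH then returns to the route at 17.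

Step 1. Retro-aldol fragmentation of the tertiary lithium aldolate, or its dehydration, may outrun the ring closure. The fallback sets out from 1 and separates the two events so that no alkoxide exists during the C–C bond formation. Soft enolisation of 1 with TMSOTf/Et3N in CH2Cl2 should give the silyl enol ether {[1-(5-bromo-2,4-difluorophenyl)ethenyl]oxy}(trimethyl)silane F2. Mukaiyama aldol addition of F2 to acetone with TiCl4 in CH2Cl2 at −78 °C should give the neutral hydroxy ketone 1-(5-bromo-2,4-difluorophenyl)-3-hydroxy-3-methylbutan-1-one F3. Cyclisation of F3 with Cs2CO3 in acetone as solvent, where any retro-aldol only regenerates the same partners, closes the ring by SNAr and returns to the route at 4.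

Step 8. Site selectivity between the two carbon–iodine bonds may be lost (arylation at C6 or double arylation), and the hindered boronate may undergo protodeboronation when the coupling is slowed to protect selectivity. The fallback sets out from 14 and uses two different halogens. Bromination of 14 with BnMe3N+ Br3− and CaCO3 in CH2Cl2/MeOH should give 6-bromo-5-hydroxy-3-iodo-7-(methoxymethoxy)-4H-chromen-4-one F4. Suzuki–Miyaura coupling of F4 with 10 [PdCl2(dppf), K2CO3, 1,4-dioxane/H2O, 50 °C] can then only take place at the C–I bond and should give 6-bromo-5-hydroxy-7-(methoxymethoxy)-3-[7-(methoxymethoxy)-2,2-dimethyl-2H-chromen-6-yl]-4H-chromen-4-one F5. B-alkyl Suzuki–Miyaura coupling of the aryl bromide F5 with the same 9-BBN reagent under Pd(OAc)2/SPhos, K3PO4, 80 °C returns to the route at 17.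

**Further compounds**

F1 | step 9 | 5-hydroxy-7-(methoxymethoxy)-3-[7-(methoxymethoxy)-2,2-dimethyl-2H-chromen-6-yl]-6-{3-methyl-3-[(trimethylsilyl)oxy]butyl}-4H-chromen-4-one | COCOc1cc2occ(-c3cc4C=CC(C)(C)Oc4cc3OCOC)c(=O)c2c(O)c1CCC(C)(C)O[Si](C)(C)C
F2 | step 1 | {[1-(5-bromo-2,4-difluorophenyl)ethenyl]oxy}(trimethyl)silane | C=C(O[Si](C)(C)C)c1cc(Br)c(F)cc1F
F3 | step 1 | 1-(5-bromo-2,4-difluorophenyl)-3-hydroxy-3-methylbutan-1-one | CC(C)(O)CC(=O)c1cc(Br)c(F)cc1F
F4 | step 8 | 6-bromo-5-hydroxy-3-iodo-7-(methoxymethoxy)-4H-chromen-4-one | COCOc1cc2occ(I)c(=O)c2c(O)c1Br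
F5 | step 8 | 6-bromo-5-hydroxy-7-(methoxymethoxy)-3-[7-(methoxymethoxy)-2,2-dimethyl-2H-chromen-6-yl]-4H-chromen-4-one | COCOc1cc2occ(-c3cc4C=CC(C)(C)Oc4cc3OCOC)c(=O)c2c(O)c1Br
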